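Read at 25 min, zeta and gamma are read late. Ash gives 18 % at 20.0 min and 18 % at 25.0 min, elm 74 % and 72 % at those times, and you can't tell those pairs apart with a scatter of 2 percentage points. So take the last readings as plateaus.

in all of them: initiator 2 mol%

| run | free monomer | protic impurity | remark | time |
|---|---|---|---|---|
| ash | 0.060 M | 0.10 M | run made earlier |  |
| elm | 0.27 M | 0.10 M | run made earlier |  |
| zeta | 0.10 M | 0.100 M |  | 25 min |
| gamma | 0.30 M | 0.100 M |  | 25 min |

| run | time / min | monomer in chains / % |
|---|---|---|
| ash | 6.00 | 8 |
| ash | 12.0 | 12 |
| ash | 20.0 | 18 |
| ash | 25.0 | 18 |
| elm | 6.00 | 66 |
| elm | 12.0 | 72 |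
| elm | 20.0 | 74 |
| elm | 25.0 | 72 |

(readings scatter by 2 percentage points)

- which of the two ends with the longer chains by the average number of monomer units in a chain (chains begun, living or dead) ("neither" if they lie within 10 %) (zeta / gamma / neither)
- average number of monomer units in a chain (chains begun, living or dead) at the end, zeta
- average number of monomer units in a chain (chains begun, living or dead) at the end, gamma

- the average divides the monomer in chains by the number of chains begun, living and dead together
- the earlier runs do not show the number of chains; that part of a forecast is a guess

Now turn the question round: what would have to be true for zeta to end longer? In the two runs, monomer in chains climbs with c(free monomer). My straight line through the last readings puts zeta at 28.3 % and gamma, just beyond elm, at 79.7 %. Dividing by the loading of 2 mol% gives 14.1 for zeta and 39.9 for gamma. Call this the floor length: monomer in chains per initiator charged. If each initiator begins one chain or none, the average (the number-average chain length) is the floor divided by the share of initiator used. The loadings are equal, so zeta ends longer only if its used share falls under 0.355 of gamma's. The readings don't show that share, so it stays a guess, but the gap is wide.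

The forecast says gamma, with 22 for zeta (12 to 27) and 37 for gamma (18 to 41): “Gamma is longer either way.” Its zeta, interpolated from the free monomer left, stands higher than my 14.1.

The flask gives gamma, with 24.0 for zeta and 45.1 for gamma.

    free monomer + initiator → living end + monomer in chains (k = 2.10 M⁻¹ min⁻¹)
    free monomer + living end → monomer in chains + living end, rate k2*[living end]*[free monomer] (k = 110 M⁻¹ min⁻¹)
    protic impurity + free monomer → quenched substrate (k = 1.40 M⁻¹ min⁻¹)
    living end → dead end (k = 0.130 min⁻¹)

Initiator used is 74.2 % in zeta and 84.1 % in gamma, a ratio of 0.882 against the 0.355 needed to turn the order. Both averages stand above my floors of 14.1 and 39.9. The simulated monomer in chains, taken per initiator used, gives 24.0 for zeta and 45.1 for gamma. On the neighbour, gamma with 0.8 mol% of initiator, it gives 78.9, and the simulated average is 78.9. Gamma barely moves after 25 min: by 250 min its monomer in chains goes from 76.0 % to 76.1 % and its average reads 44.7. Zeta's free monomer falls from 4.85 % to 0 % by then, its quenched substrate rises from 59.5 % to 63.8 %, its monomer in chains rises from 35.7 % to 36.2 %, and its average reads 23.2.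

The data come from a simulation from invented constants, noise included.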